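- In the first 0.667 h of the cedar run, ring climbs to 78.0% of the charge, an average start slope of 1.17 /h.
- Extended, that slope meets the last reading, 90.3%, at 0.772 h: this is the knee. Past it, between 4.00 h and 8.00 h, the slope is 0.00275 /h, far flatter than at the start.
- Open dimer is level from the first reading, 4.4% then and 4.4% at the end. The readings leave 5.30% of the charge unshown, as substrate, dormant form and side product together.
- The step to ring takes one substrate, while open dimer and side product need two partners. So the level should sink as the charge rises, and it does: at 6.00 h oak reads 81.1%, lower than cedar's 89.9% at that time.
- Take λ = 4.79 /M, the loss per molar: the fraction of the charge not found as ring at a run's last reading, divided by the charged concentration, here read from maple.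
- Cedar reads 4.85 /M and oak 4.30 /M, so λ sags at the highest charge.

| flask | substrate | remark | time |
|---|---|---|---|
| cedar | 0.020 M | run made earlier |  |
| maple | 0.028 M | run made earlier |  |
| oak | 0.044 M | run made earlier |  |
| ochre | 0.020 M | one stirred flow tank at steady state, fed with the mixture as stated, mean residence time 8.0 h |  |
| red | 0.020 M | a closed flask charged with all of it at once and left for 8.0 h | 8.0 h |
| green | 0.020 M | a tube with plug flow, the mixed feed as stated, residence time 8.0 h | 8.0 h |

- cedar (time / h: ring / %, open dimer / %): 0.667: 78.0, 4.4; 2.00: 87.1, 4.2; 4.00: 89.2, 4.2; 6.00: 89.9, 4.2; 8.00: 90.3, 4.4
- maple (time / h: ring / %, open dimer / %): 0.500: 69.8, 5.1; 1.00: 81.0, 6.1; 2.00: 84.4, 5.3; 3.00: 86.0, 5.9; 6.00: 86.6, 6.0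
- oak (time / h: ring / %, open dimer / %): 1.33: 78.2, 8.9; 2.50: 79.5, 8.2; 4.00: 80.3, 8.6; 5.00: 80.8, 8.8; 6.00: 81.1, 8.7

(scatter of a reading: 0.3 percentage points)

- percentages count the substrate that a species holds: one open dimer or side product counts as two
- the stated concentrations are those of everything mixed, before any reaction; amounts are the same in each set-up
- what was read earlier has a scatter of 0.3 percentage points, one standard deviation
- reactions considered so far: substrate -> ring; 2 substrate <-> open dimer; substrate + ring -> side product; substrate <-> dormant form
- the earlier runs were made in a closed, stirred flask

* the set-up with the highest share of ring in all that became ring or open dimer or side product, at the outlet or at the end ("none" if the first two lie within 2 percentage points) (ochre / red / green / none)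
* share of ring in all that became ring or open dimer or side product, at the outlet or at the end, ochre
* share of ring in all that became ring or open dimer or side product, at the outlet or at the end, red
* share of ring in all that became ring or open dimer or side product, at the outlet or at the end, green

- My reckoning: red follows the closed-flask history and green's tube repeats it, so both should hold near 90.4% of the charge as ring. I take that figure as the share asked, counting the rest of the charge as open dimer and side product. λ gives me no number for ochre's tank.
- The forecast says ochre 91.6%, red 90.6%, green 90.6%, verdict none: “Dimer vanishes, but side product grows because substrate always meets ring.”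
- The flask gives ochre 88.8%, red 90.1%, green 90.1%, verdict none; the gap of 1.3 percentage points is below the margin.

    substrate → ring (k = 0.0530 /min)
    2 substrate ⇌ open dimer (K = 1500 /M, k = 0.130 /M/min)
    substrate + ring → side product (k = 0.180 /M/min)
    substrate ⇌ dormant form (K = 0.340, k = 0.00360 /min)

- In red, substrate goes to ring with a half-life of 0.22 h by that step alone, while ring goes to side product with a half-life of 3.2 h by that step alone, the substrate as charged, a far longer time. Reckoned from the share rather than from the charge, red's loss per molar is 4.94 /M, beside λ at 4.79 /M. In a second flask, red with its substrate raised to 0.0323 M, the share has moved by 5 points, and λ reckons 5.9 points.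

The earlier runs and the new flask are simulated for an exercise, noise included.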